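**Retrosynthetic overview**
- The target is a 2,2-dialkylchroman-4-one. The C2–O1 ether bond is cut (retro-oxa-Michael) to give a 2'-hydroxyaryl β-methyl-β-alkyl enone; closing this bond forms the pyranone ring and sets the only stereocentre.
- The enone C=C is cut (retro-aldol condensation) to 1-(4-bromo-2,5-dihydroxyphenyl)ethanone and 6-hydroxy-6-methylheptan-2-one. Condensation and ring closure run in one flask under one chiral amine catalyst.
- The aryl ketone comes from C-acetylation of bromohydroquinone, so bromine is in place from the start. The hydroxy ketone comes from Markovnikov hydration of 6-methylhept-5-en-2-one.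
- The benzene ring is bought; the pyranone ring is the only ring made, and it is made last. No protecting groups are used.

Assumption: the sense of induction in step 3 cannot be derived with certainty. The quinine-derived amine is written; if it gives the (S)-enantiomer, the pseudoenantiomeric quinidine-derived amine is used under the same conditions.

**Step 1**
Reactants: 1 bromohydroquinone (2-bromobenzene-1,4-diol); 2 acetic acid
Product: 3 1-(4-bromo-2,5-dihydroxyphenyl)ethan-1-one
Conditions: AcOH (solvent), BF3·OEt2 (3 equiv), 110 °C, 3 h; then H2O
Reagents that add atoms: acetic acid (2), CC(=O)O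
Why: BF3-promoted Friedel–Crafts C-acylation (Fries-type, through the aryl acetate) goes ortho to a hydroxyl and para to bromine, which avoids the crowded site between Br and OH and is the open position least deactivated by the halogen; the product is held as its BF2 chelate, which stops a second acylation.

**Step 2**
Reactants: 4 6-methylhept-5-en-2-one
Product: 5 6-hydroxy-6-methylheptan-2-one
Conditions: 35% aq. H2SO4, 0 °C to rt, 16 h
Reagents that add atoms: water, O
Why: Acid-catalysed Markovnikov hydration of the trisubstituted alkene through the tertiary carbocation gives the tertiary alcohol and leaves the ketone untouched.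

**Step 3**
Reactants: 3 1-(4-bromo-2,5-dihydroxyphenyl)ethan-1-one; 5 6-hydroxy-6-methylheptan-2-one (2 equiv)
Product: 7 (2R)-7-bromo-6-hydroxy-2-(4-hydroxy-4-methylpentyl)-2-methyl-2,3-dihydro-4H-chromen-4-one, via enone 6 (not isolated)
Conditions: (8S,9S)-9-amino-9-deoxy-epi-quinine (20 mol%), 2-fluorobenzoic acid (40 mol%), 4 Å MS, toluene/2-MeTHF (4:1), 40 °C, Ar, 72 h; then aq. citric acid
Reagents that add atoms: none
Why: Proposed new method: a catalytic enantioselective Kabbe chromanone synthesis, in which the primary amine of the cinchona catalyst condenses with the ortho-hydroxyaryl ketone 3 (ketimine/enamine), carries out the aldol condensation with 5 (loss of water, taken up by the sieves) and holds the resulting enone 6 as a conjugated iminium ion whose E and Z forms interconvert through the dienamine; the N-bound cinchona framework blocks one face while the quinuclidinium carboxylate hydrogen-bonds the 2-hydroxyl oxygen and guides it to the open face of the β-carbon in a 6-endo oxa-Michael addition, which forms the C2–O1 bond and sets the (R) tetrasubstituted centre under Curtin–Hammett control; turnover is driven by transimination from the product, which is no longer a hydrogen-bond-stabilised ortho-hydroxy ketimine, onto fresh 3; the 5-hydroxyl cannot reach the β-carbon and the tertiary alcohol is a far weaker nucleophile than the phenol; the closest known reaction types are the racemic pyrrolidine-mediated Kabbe condensation and cinchona primary-amine iminium-catalysed oxa- and sulfa-Michael additions to enones.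

**Compound list**
1 | bromohydroquinone (2-bromobenzene-1,4-diol) | Oc1ccc(O)c(Br)c1 | starting material
2 | acetic acid | CC(=O)O | starting material
3 | 1-(4-bromo-2,5-dihydroxyphenyl)ethan-1-one | CC(=O)c1cc(O)c(Br)cc1O | intermediate
4 | 6-methylhept-5-en-2-one | CC(=O)CCC=C(C)C | starting material
5 | 6-hydroxy-6-methylheptan-2-one | CC(=O)CCCC(C)(C)O | intermediate
6 | (E)-1-(4-bromo-2,5-dihydroxyphenyl)-7-hydroxy-3,7-dimethyloct-2-en-1-one (equilibrating with its Z isomer, carried mainly as the iminium ion of the catalyst) | CC(C)(O)CCC/C(C)=C/C(=O)c1cc(O)c(Br)cc1O | intermediate
7 | (2R)-7-bromo-6-hydroxy-2-(4-hydroxy-4-methylpentyl)-2-methyl-2,3-dihydro-4H-chromen-4-one | CC(C)(O)CCC[C@]1(C)CC(=O)c2cc(O)c(Br)cc2O1 | target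

**Step count**
Total steps: 3. Longest linear sequence: 2 (1 → 3 → 7, or 4 → 5 → 7).

**Steps most likely to fail**

Step 3 (the proposed new step). The risks are low enantiomeric excess from a racemic background cyclisation of free enone 6, erosion of enantiomeric excess by reversible ring opening (retro-oxa-Michael) at long reaction times, incomplete E/Z equilibration, and slow turnover of the stable ketimine of 3. The fallback uses known chemistry and sets out from 3 and 5. The classical Kabbe condensation (pyrrolidine, 1 equiv, MeOH, 50 °C) gives racemic 7-bromo-6-hydroxy-2-(4-hydroxy-4-methylpentyl)-2-methylchroman-4-one F3. Preparative chiral SFC on an amylose tris(3,5-dimethylphenylcarbamate) phase (CO2/MeOH) separates it into the (R)-enantiomer and the (2S)-7-bromo-6-hydroxy-2-(4-hydroxy-4-methylpentyl)-2-methyl-2,3-dihydro-4H-chromen-4-one F4, which is discarded. The fallback comes back to the route at 7.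

Step 1. The risk is acylation at the site meta to bromine (giving the 3-bromo isomer) or diacylation. The fallback sets out from 1. Methylation (Me2SO4, K2CO3, acetone, reflux) gives 2-bromo-1,4-dimethoxybenzene F1. Friedel–Crafts acetylation (AcCl, AlCl3, CH2Cl2, 0 °C) then enters para to bromine, as is established for acylation and formylation of this ether, and gives 1-(4-bromo-2,5-dimethoxyphenyl)ethan-1-one F2. BBr3 (CH2Cl2, −78 °C to rt) cleaves both methyl ethers, and the fallback comes back to the route at 3.

Step 2. The risks are incomplete hydration (it is an equilibrium), acid-induced cyclodehydration of the δ-hydroxy ketone to a dihydropyran, and loss of the water-soluble product on work-up. The fallback sets out from 4 and replaces ionic hydration with a radical one: Mukaiyama hydration (Co(acac)2 cat., PhSiH3, O2 1 atm, THF, rt) adds a hydrogen atom to the alkene, traps the tertiary radical with O2 and reduces the peroxide under neutral conditions. It comes back to the route at 5 and makes no new compound (F0).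

**Further compounds**
F1 | step 1 | 2-bromo-1,4-dimethoxybenzene | COc1ccc(OC)c(Br)c1
F2 | step 1 | 1-(4-bromo-2,5-dimethoxyphenyl)ethan-1-one | CC(=O)c1cc(OC)c(Br)cc1OC
F0 | step 2 | none | none
F3 | step 3 | racemic 7-bromo-6-hydroxy-2-(4-hydroxy-4-methylpentyl)-2-methylchroman-4-one | CC(C)(O)CCCC1(C)CC(=O)c2cc(O)c(Br)cc2O1
F4 | step 3 | (2S)-7-bromo-6-hydroxy-2-(4-hydroxy-4-methylpentyl)-2-methyl-2,3-dihydro-4H-chromen-4-one | CC(C)(O)CCC[C@@]1(C)CC(=O)c2cc(O)c(Br)cc2O1
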